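I counted half-lives.

| flask | substrate | catalyst | remark | time |
|---|---|---|---|---|
| zeta | 0.071 M | 0.5 mol% | the very flask that is asked about, followed so far |  |
| flask | 0.071 M | 0.5 mol% |  | 8.0 d |

- zeta (time / h: target / %): 12.0: 28.6; 20.0: 30.4; 30.0: 30.6; 40.0: 29.0; 72.0: 27.1; 96.0: 25.5; 144: 23.6

(scatter of a reading: 0.3 percentage points)

- Sunday's: at 8.0 d add substrate, 50.0% of the amount charged, then wait 15 d
- Thursday's: at 8.0 d take out 90% of the target then present, then wait 15 d
- Saturday's: change nothing and wait 15 d more
- Monday's: at 8.0 d add catalyst, 100% of the amount charged, then wait 15 d

- target taken out counts as made
- additions bring no volume worth counting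

- target, in percent of the substrate first charged, at 8.0 d
- the option that brings most further target ("none" if no option brings more than 2 percentage points) (Sunday's / Thursday's / Saturday's / Monday's / none)
- target present, with what was taken out counted in, in percent of the substrate first charged, after Sunday's
- target present, with what was taken out counted in, in percent of the substrate first charged, after Thursday's

The bench rule says a reaction is over after 4 half-lives. In the zeta run, target stood 2 percentage points under its peak reading of 30.6% at 12.0 h, which gave a rise half-life of 3.05 h. By the rule, target should have held that peak until 8.0 d. But the rule broke on a ratio: the reading at 144 h was 0.771 of the peak, a drop of 7 points against a scatter of 0.3 points. A second clock was running.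

The fall eased from 40.0 h onward, and its speed halved in 78.9 h. That time, the sag half-life, was a rough reading, but 25.9 times the rise half-life. Carrying the easing forward gave a floor of 20.0% of the charge, and 22.3% at 8.0 d.

The wait of 15 d was 4.56 sag half-lives, which leaves 4.23% of a gap, so I let each option reach its floor. I assumed a balance, the floor being a fixed share of whatever stayed in the flask. I then reckoned Saturday's and Monday's near 20.0%, under 22.3%. I reckoned Sunday's at 29.9%. I reckoned that Thursday's banked 20.1% and came to 36.0% in total, so I chose Thursday's.

The forecast said 22%, Thursday's, and totals of 20.5% after Sunday's and 29% after Thursday's, both under mine: “I favour equilibrium with a slow drain, but with real doubt.”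

The flask gave 22.6% at 8.0 d and Thursday's as best, with 31.6% after Sunday's and 37.0% after Thursday's.

    target + catalyst ⇌ isomer of the product C + catalyst, rate k1*[catalyst]*[target] forward; the back reaction follows from the equilibrium constant (K = 0.460, k = 0.0770 M⁻¹ s⁻¹)
    target + catalyst ⇌ isomer of the product A + catalyst, rate k2*[catalyst]*[target] forward; the back reaction follows from the equilibrium constant (K = 0.330, k = 0.0430 M⁻¹ s⁻¹)
    substrate ⇌ target (K = 0.770, k = 2.60 × 10⁻⁵ s⁻¹)
    isomer of the product A + catalyst ⇌ isomer of the product B + catalyst, rate k4*[catalyst]*[isomer of the product A] forward; the back reaction follows from the equilibrium constant (K = 5.10, k = 0.0340 M⁻¹ s⁻¹)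

Catalyst in the flask stood at 100% at 192 h, the pseudo-first-order case for the steps that use it, and I assumed the sag half-life stretched with the loading for the neighbour flask with 0.2 mol% catalyst: 197 h. By my count the flask had 2.43 sag half-lives behind it at 8.0 d, while that neighbour flask had 0.975. With fewer counted, I reckoned a wider gap above my floor for that neighbour flask, at 26.5% target. That neighbour flask held 26.5% target at 192 h.

All runs were generated by integration from invented constants; noise was put on by code.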